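**Retrosynthetic overview**

1. Target ⇐ O‑debenzylation ⇐ Felkin‑controlled reduction of the benzylic ketone of a trans‑α‑benzyl‑β‑aroyl‑γ‑butyrolactone.
2. Aroyl group ⇐ ozonolysis of a 1‑arylprop‑1‑enyl group; α‑benzyl group ⇐ trans‑selective alkylation of the lactone enolate.
3. β‑Alkenyl‑γ‑butyrolactone (the only ring, formed first) ⇐ orthoester Claisen [3,3] rearrangement of the cyclic ketene acetal of a (Z)‑2‑aryl‑2‑ene‑1,4‑diol. This step forms the C3–C4 bond, closes the lactone and transfers the carbinol chirality to C4.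
4. Diol ⇐ Cu‑catalysed anti‑arylmagnesiation of (R)‑but‑3‑yn‑2‑ol, trapped with formaldehyde. All three stereocentres descend from this one purchased centre.

Assumption: (R)‑but‑3‑yn‑2‑ol (≥98% ee), 3,4‑dimethoxyphenylmagnesium bromide (THF solution) and 4‑(benzyloxy)‑3‑methoxybenzyl bromide are bought as such.

**Route**

Step 1
Reactants: 1 (R)‑but‑3‑yn‑2‑ol; 2 3,4‑dimethoxyphenylmagnesium bromide; 3 formaldehyde (as paraformaldehyde)
Product: 5 (2Z,4R)‑3‑(3,4‑dimethoxyphenyl)pent‑2‑ene‑1,4‑diol, via alkenylmagnesium chelate 4 (not isolated)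
Conditions: 2 (3 equiv), CuI (10 mol%), THF, 0 °C → reflux; then (CH2O)n (excess), 0 °C → rt; aq NH4Cl
Reagents that add atoms: 3,4‑dimethoxyphenylmagnesium bromide 2 (COc1ccc([Mg]Br)cc1OC); formaldehyde 3 (C=O)
Why: Copper‑catalysed anti‑carbomagnesiation of the propargylic alkoxide puts the aryl group on the carbinol‑side alkyne carbon and magnesium on the terminal carbon in a five‑membered chelate, so trapping with formaldehyde fixes CH2OH cis to the carbinol carbon (Z) while the purchased (R)‑centre is untouched.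

Step 2
Reactants: 5 (2Z,4R)‑3‑(3,4‑dimethoxyphenyl)pent‑2‑ene‑1,4‑diol; 6 triethyl orthoacetate
Product: 9 (4S)‑4‑[(1Z)‑1‑(3,4‑dimethoxyphenyl)prop‑1‑en‑1‑yl]oxolan‑2‑one, via cyclic orthoester 7 (not isolated), via cyclic ketene acetal 8 (not isolated)
Conditions: 6 (5 equiv), EtCO2H (5 mol%), o‑xylene, 145 °C, EtOH distilled off
Reagents that add atoms: triethyl orthoacetate 6 (CCOC(C)(OCC)OCC)
Why: Orthoester (Johnson–Claisen) [3,3]‑sigmatropic rearrangement in which ketene acetal 8 breaks the secondary allylic C–O bond and forms the C3–C4 bond at the unhindered CH terminus (the other terminus would become a quaternary carbon and lose styrene conjugation), contracting the dioxepine directly to the γ‑lactone, while suprafacial 1,3‑chirality transfer with the methyl group held outside by A(1,3) strain against the cis CH2O arm turns the (R)‑carbinol centre into (S)‑C4.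

Step 3
Reactants: 9 (4S)‑4‑[(1Z)‑1‑(3,4‑dimethoxyphenyl)prop‑1‑en‑1‑yl]oxolan‑2‑one; 10 4‑(benzyloxy)‑3‑methoxybenzyl bromide
Product: 12 (3R,4S)‑3‑{[4‑(benzyloxy)‑3‑methoxyphenyl]methyl}‑4‑[(1Z)‑1‑(3,4‑dimethoxyphenyl)prop‑1‑en‑1‑yl]oxolan‑2‑one, via lithium enolate 11 (not isolated)
Conditions: LDA (1.1 equiv), THF, −78 °C; then 10 (1.2 equiv), DMPU, −78 → −40 °C
Reagents that add atoms: 4‑(benzyloxy)‑3‑methoxybenzyl bromide 10 (COc1cc(CBr)ccc1OCc1ccccc1)
Why: Lactone enolate alkylation in which the benzylic bromide approaches the planar enolate anti to the bulky C4 alkenyl group, giving the 3,4‑trans product with (3R) configuration.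

Step 4
Reactants: 12 (3R,4S)‑3‑{[4‑(benzyloxy)‑3‑methoxyphenyl]methyl}‑4‑[(1Z)‑1‑(3,4‑dimethoxyphenyl)prop‑1‑en‑1‑yl]oxolan‑2‑one
Product: 14 (3R,4R)‑3‑{[4‑(benzyloxy)‑3‑methoxyphenyl]methyl}‑4‑(3,4‑dimethoxybenzoyl)oxolan‑2‑one, via ozonide 13 (not isolated)
Conditions: O3, CH2Cl2, −78 °C (Sudan Red 7B end‑point); then Me2S, −78 °C → rt
Reagents that add atoms: ozone ([O-][O+]=O)
Why: Ozonolysis with reductive work‑up, in which the electron‑rich trisubstituted styrene double bond reacts far faster than the arenes and the aryl ketone is unveiled under neutral conditions that leave both stereocentres untouched (only the CIP descriptor at C4 changes).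

Step 5
Reactants: 14 (3R,4R)‑3‑{[4‑(benzyloxy)‑3‑methoxyphenyl]methyl}‑4‑(3,4‑dimethoxybenzoyl)oxolan‑2‑one
Product: 15 (3R,4R)‑3‑{[4‑(benzyloxy)‑3‑methoxyphenyl]methyl}‑4‑[(S)‑(3,4‑dimethoxyphenyl)(hydroxy)methyl]oxolan‑2‑one
Conditions: L‑Selectride (1.2 equiv), THF, −78 °C, 1 h; AcOH quench at −78 °C
Reagents that add atoms: none
Why: Felkin–Anh‑controlled ketone reduction in which the bulky hydride attacks the aroyl carbonyl anti to the larger C3 branch at C4 and over the C4–H, giving the (S)‑carbinol, while the lactone is inert at −78 °C and the cold acidic quench prevents translactonisation.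

Step 6
Reactants: 15 (3R,4R)‑3‑{[4‑(benzyloxy)‑3‑methoxyphenyl]methyl}‑4‑[(S)‑(3,4‑dimethoxyphenyl)(hydroxy)methyl]oxolan‑2‑one
Product: 16 (3R,4R)‑4‑[(S)‑(3,4‑dimethoxyphenyl)(hydroxy)methyl]‑3‑[(4‑hydroxy‑3‑methoxyphenyl)methyl]oxolan‑2‑one
Conditions: H2 (1 atm), 10% Pd/C, EtOAc, rt, stopped at 1 equiv H2
Reagents that add atoms: none
Why: Catalytic hydrogenolysis of the aryl benzyl ether is much faster under neutral conditions than hydrogenolysis of the secondary benzylic C–OH bond, so the phenol is freed without touching any stereocentre.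

**Compound list**

1 | (R)‑but‑3‑yn‑2‑ol | C[C@@H](O)C#C | starting material
2 | 3,4‑dimethoxyphenylmagnesium bromide | COc1ccc([Mg]Br)cc1OC | starting material
3 | formaldehyde (as paraformaldehyde) | C=O | starting material
4 | (5R)‑4‑(3,4‑dimethoxyphenyl)‑5‑methyl‑2,5‑dihydro‑1,2‑oxamagnesole (chelated (Z)‑alkenylmagnesium alkoxide) | C[C@H]1O[Mg]C=C1c1ccc(OC)c(OC)c1 | intermediate
5 | (2Z,4R)‑3‑(3,4‑dimethoxyphenyl)pent‑2‑ene‑1,4‑diol | C[C@@H](O)/C(c1ccc(OC)c(OC)c1)=C\CO | intermediate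
6 | triethyl orthoacetate | CCOC(C)(OCC)OCC | starting material
7 | (4R)‑5‑(3,4‑dimethoxyphenyl)‑2‑ethoxy‑2,4‑dimethyl‑4,7‑dihydro‑1,3‑dioxepine (C2 epimers) | CCOC1(C)OCC=C(c2ccc(OC)c(OC)c2)[C@@H](C)O1 | intermediate
8 | (4R)‑5‑(3,4‑dimethoxyphenyl)‑4‑methyl‑2‑methylidene‑4,7‑dihydro‑1,3‑dioxepine | C=C1OCC=C(c2ccc(OC)c(OC)c2)[C@@H](C)O1 | intermediate
9 | (4S)‑4‑[(1Z)‑1‑(3,4‑dimethoxyphenyl)prop‑1‑en‑1‑yl]oxolan‑2‑one | O=C1C[C@H](CO1)/C(c2ccc(OC)c(OC)c2)=C/C | intermediate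
10 | 4‑(benzyloxy)‑3‑methoxybenzyl bromide | COc1cc(CBr)ccc1OCc1ccccc1 | starting material
11 | lithium enolate of 9 | [Li]OC1=C[C@H](CO1)/C(c2ccc(OC)c(OC)c2)=C/C | intermediate
12 | (3R,4S)‑3‑{[4‑(benzyloxy)‑3‑methoxyphenyl]methyl}‑4‑[(1Z)‑1‑(3,4‑dimethoxyphenyl)prop‑1‑en‑1‑yl]oxolan‑2‑one | COc1cc(C[C@H]2C(=O)OC[C@@H]2/C(c2ccc(OC)c(OC)c2)=C/C)ccc1OCc1ccccc1 | intermediate
13 | secondary ozonide (1,2,4‑trioxolane) of 12, mixture at the two new ring carbons | COc1cc(C[C@H]2C(=O)OC[C@@H]2C2(OOC(C)O2)c2ccc(OC)c(OC)c2)ccc1OCc1ccccc1 | intermediate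
14 | (3R,4R)‑3‑{[4‑(benzyloxy)‑3‑methoxyphenyl]methyl}‑4‑(3,4‑dimethoxybenzoyl)oxolan‑2‑one | COc1cc(C[C@H]2C(=O)OC[C@@H]2C(=O)c2ccc(OC)c(OC)c2)ccc1OCc1ccccc1 | intermediate
15 | (3R,4R)‑3‑{[4‑(benzyloxy)‑3‑methoxyphenyl]methyl}‑4‑[(S)‑(3,4‑dimethoxyphenyl)(hydroxy)methyl]oxolan‑2‑one | COc1cc(C[C@H]2C(=O)OC[C@@H]2[C@H](O)c2ccc(OC)c(OC)c2)ccc1OCc1ccccc1 | intermediate
16 | (3R,4R)‑4‑[(S)‑(3,4‑dimethoxyphenyl)(hydroxy)methyl]‑3‑[(4‑hydroxy‑3‑methoxyphenyl)methyl]oxolan‑2‑one | COc1cc(C[C@H]2C(=O)OC[C@@H]2[C@H](O)c2ccc(OC)c(OC)c2)ccc1O | target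

**Step count and risks**

Total step count: 6. Longest linear sequence: 6 (1 → 5 → 9 → 12 → 14 → 15 → 16).

The three steps most likely to fail:

Step 1 (one‑pot arylmagnesiation and hydroxymethylation). The chelated alkenylmagnesium may react sluggishly with paraformaldehyde, and excess Grignard competes for it. The fallback sets out from 1 and 2. The same Cu‑catalysed arylmagnesiation is run to 4, but the flask is quenched with CO2 instead of formaldehyde. Acidic work‑up closes the (Z)‑hydroxy acid to the butenolide (5R)‑4‑(3,4‑dimethoxyphenyl)‑5‑methylfuran‑2(5H)‑one F1, whose ring locks the alkene geometry. DIBAL‑H (3 equiv, CH2Cl2, −78 → 0 °C) then reduces F1 to the diol, and the route is rejoined at 5.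

Step 2 (orthoester Claisen under hot, weakly acidic conditions). The electron‑rich cinnamyl‑type primary alcohol can ionise and cyclise to a 2,5‑dihydrofuran, and some rearrangement through the primary oxygen is possible. The fallback sets out from 5. Selective silylation of the primary hydroxyl (TBSCl, imidazole, CH2Cl2, 0 °C) gives (2R,3Z)‑5‑[(tert‑butyldimethylsilyl)oxy]‑3‑(3,4‑dimethoxyphenyl)pent‑3‑en‑2‑ol F2. A neutral Eschenmoser–Claisen rearrangement with N,N‑dimethylacetamide dimethyl acetal (toluene, 110 °C) can then only proceed through the secondary oxygen. It gives (3S,4Z)‑3‑{[(tert‑butyldimethylsilyl)oxy]methyl}‑4‑(3,4‑dimethoxyphenyl)‑N,N‑dimethylhex‑4‑enamide F3 with the same chirality transfer. HCl in MeOH removes the silyl group and the γ‑hydroxy amide lactonises, which comes back to the route at 9.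

Step 5 (diastereoselective reduction). The Felkin preference is a prediction, not a measured result, and may be modest or reversed; the new alkoxide could also translactonise if the mixture warms. The fallback sets out from 14. If hydride reduction gives mainly the epimeric carbinol (3R,4R)‑3‑{[4‑(benzyloxy)‑3‑methoxyphenyl]methyl}‑4‑[(R)‑(3,4‑dimethoxyphenyl)(hydroxy)methyl]oxolan‑2‑one F4, that alcohol is inverted by a Mitsunobu reaction (4‑nitrobenzoic acid, PPh3, DIAD, THF, 0 °C). This gives (S)‑[(3R,4R)‑4‑{[4‑(benzyloxy)‑3‑methoxyphenyl]methyl}‑5‑oxooxolan‑3‑yl](3,4‑dimethoxyphenyl)methyl 4‑nitrobenzoate F5. Mild methanolysis (K2CO3, MeOH, 0 °C) then returns to the route at 15.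

Further compounds
F1 | step 1 | (5R)‑4‑(3,4‑dimethoxyphenyl)‑5‑methylfuran‑2(5H)‑one | C[C@H]1OC(=O)C=C1c1ccc(OC)c(OC)c1
F2 | step 2 | (2R,3Z)‑5‑[(tert‑butyldimethylsilyl)oxy]‑3‑(3,4‑dimethoxyphenyl)pent‑3‑en‑2‑ol | C[C@@H](O)/C(c1ccc(OC)c(OC)c1)=C\CO[Si](C)(C)C(C)(C)C
F3 | step 2 | (3S,4Z)‑3‑{[(tert‑butyldimethylsilyl)oxy]methyl}‑4‑(3,4‑dimethoxyphenyl)‑N,N‑dimethylhex‑4‑enamide | CN(C)C(=O)C[C@H](CO[Si](C)(C)C(C)(C)C)/C(c1ccc(OC)c(OC)c1)=C/C
F4 | step 5 | (3R,4R)‑3‑{[4‑(benzyloxy)‑3‑methoxyphenyl]methyl}‑4‑[(R)‑(3,4‑dimethoxyphenyl)(hydroxy)methyl]oxolan‑2‑one | COc1cc(C[C@H]2C(=O)OC[C@@H]2[C@@H](O)c2ccc(OC)c(OC)c2)ccc1OCc1ccccc1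
F5 | step 5 | (S)‑[(3R,4R)‑4‑{[4‑(benzyloxy)‑3‑methoxyphenyl]methyl}‑5‑oxooxolan‑3‑yl](3,4‑dimethoxyphenyl)methyl 4‑nitrobenzoate | COc1cc(C[C@H]2C(=O)OC[C@@H]2[C@H](OC(=O)c2ccc(cc2)[N+](=O)[O-])c2ccc(OC)c(OC)c2)ccc1OCc1ccccc1
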